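**Retrosynthetic overview**
1. Target ⇐ (13R,14S)-labd-8(17)-ene-14,15-diol, by selective acetylation of the primary hydroxyl.
2. Diol ⇐ C12–C13 disconnection: the C12 Grignard reagent of the bicyclic part plus (2R,3R)-2,3-epoxybutan-1-ol. Rear-side attack at oxirane C3 sets C13, and C14 comes in with the epoxide (proposed new, chelate-directed step).
3. Epoxide ⇐ (E)-but-2-en-1-ol (Sharpless epoxidation); C12 bromide ⇐ (+)-sclareolide (lactone reduction, dehydration to the 8(17)-alkene, OH → Br).
4. Rings: rings A and B with C5, C9 and C10 are taken intact from sclareolide, whose lactone ring is opened first. The only ring built is the oxirane, made on the side branch and opened in the coupling.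

Assumption: (+)-sclareolide and (E)-but-2-en-1-ol are taken as commercial, so the decalin stereocentres are bought and only C13 and C14 have to be set.

**Step 1**
Reactants: 1 (+)-sclareolide
Product: 2 diol (13,14,15,16-tetranorlabdane-8α,12-diol)
Conditions: LiAlH4, THF, 0 °C → rt; H2O work-up
Reagents that add atoms: none
Why: Hydride reduction of a lactone (LiAlH4) opens the γ-lactone to the 8α,12-diol without touching C5, C8, C9 or C10.

**Step 2**
Reactants: 2 diol (13,14,15,16-tetranorlabdane-8α,12-diol)
Product: 3 hydroxy acetate (8α-hydroxy-13,14,15,16-tetranorlabdan-12-yl acetate)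
Conditions: Ac2O, pyridine, CH2Cl2, rt
Reagents that add atoms: acetic anhydride, CC(=O)OC(C)=O
Why: Acylation (nucleophilic acyl substitution) is confined to the primary 12-OH because the hindered tertiary 8α-OH does not react with Ac2O/pyridine at room temperature.

**Step 3**
Reactants: 3 hydroxy acetate (8α-hydroxy-13,14,15,16-tetranorlabdan-12-yl acetate)
Product: 5 exocyclic alkene acetate (13,14,15,16-tetranorlabd-8(17)-en-12-yl acetate), via chlorosulfite ester 4 (not isolated)
Conditions: SOCl2, pyridine, CH2Cl2, −78 °C; chromatography on AgNO3-impregnated silica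
Reagents that add atoms: none
Why: E2 dehydration through chlorosulfite 4: the equatorial C8–O bond has no anti-periplanar ring hydrogen but any C17 hydrogen can rotate anti, so pyridine gives mainly the exocyclic 8(17)-alkene (Hofmann-type regiochemistry), the minor 7-ene and 8(9)-ene isomers being removed on the silver-loaded silica.

**Step 4**
Reactants: 5 exocyclic alkene acetate (13,14,15,16-tetranorlabd-8(17)-en-12-yl acetate)
Product: 6 alcohol (13,14,15,16-tetranorlabd-8(17)-en-12-ol)
Conditions: K2CO3 (0.2 equiv), MeOH, rt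
Reagents that add atoms: none
Why: Base-catalysed transesterification (methanolysis of the acetate) frees the primary alcohol, and the alkene and all stereocentres are inert to K2CO3/MeOH.

**Step 5**
Reactants: 6 alcohol (13,14,15,16-tetranorlabd-8(17)-en-12-ol)
Product: 8 bromide (12-bromo-13,14,15,16-tetranorlabd-8(17)-ene), via alkoxyphosphonium bromide 7 (not isolated)
Conditions: CBr4, PPh3, CH2Cl2, 0 °C
Reagents that add atoms: carbon tetrabromide, BrC(Br)(Br)Br
Why: Appel reaction: bromide displaces triphenylphosphine oxide from alkoxyphosphonium 7 by SN2 at the unhindered primary carbon under neutral conditions that leave the exocyclic alkene alone.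

**Step 6**
Reactants: 9 (E)-but-2-en-1-ol
Product: 10 epoxy alcohol ([(2R,3R)-3-methyloxiran-2-yl]methanol)
Conditions: Ti(OiPr)4 (5 mol %), D-(−)-diisopropyl tartrate (6 mol %), t-BuOOH, 4 Å MS, CH2Cl2, −20 °C
Reagents that add atoms: tert-butyl hydroperoxide, CC(C)(C)OO
Why: Sharpless asymmetric epoxidation: the titanium–D-(−)-tartrate complex delivers the peroxide oxygen to one face of the E-allylic alcohol, fixing both oxirane carbons as (2R,3R), that is the later C14 and the C13 carbon that will be inverted.

**Step 7**
Reactants: 8 bromide (12-bromo-13,14,15,16-tetranorlabd-8(17)-ene); 10 epoxy alcohol ([(2R,3R)-3-methyloxiran-2-yl]methanol)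
Product: 13 diol ((13R,14S)-labd-8(17)-ene-14,15-diol), via Grignard reagent 11 (not isolated), via aluminium chelate 12 (not isolated)
Conditions: AlMe3 (1.5 equiv), 2,6-tBu2-4-MeC6H2OH (3.0 equiv), PhMe, rt, then 10 (1.5 equiv), −78 → −20 °C; 11 [from 8, Mg, THF, 45 °C], CuBr·SMe2 (10 mol %), −78 → −30 °C; aq. potassium sodium tartrate
Reagents that add atoms: none
Why: Proposed new method: protonolysis of MeAl(OAr)2 by 10 gives alkoxide 12, whose aluminium also binds the oxirane oxygen in a five-membered chelate, so that (as in the known C3-selective openings of 2,3-epoxy alcohols by AlMe3 or under Ti(OiPr)4) the C3–O bond lying outside the chelate ring is the activated one while the two bulky, non-transferable aryloxides screen C2; the soft alkylcopper generated catalytically from 11 (monovalent copper) then attacks C3 from the rear in an SN2 ring opening, forging C12–C13 and setting C13 (R) by inversion while C14 (S) is carried over from C2 of 10; the closest known reaction types are the trialkylaluminium C3-alkylation of 2,3-epoxy alcohols and the copper-catalysed Grignard opening of epoxides, which have not been joined for a primary alkyl nucleophile on an unprotected epoxy alcohol.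

**Step 8**
Reactants: 13 diol ((13R,14S)-labd-8(17)-ene-14,15-diol)
Product: 14 target ((13R,14S)-14-hydroxylabd-8(17)-en-15-yl acetate)
Conditions: AcCl (1.05 equiv), 2,4,6-collidine, CH2Cl2, −78 °C
Reagents that add atoms: acetyl chloride, CC(Cl)=O
Why: Kinetically controlled acylation with AcCl and a hindered pyridine base at −78 °C esterifies the primary hydroxyl of the 1,2-diol much faster than the secondary one, and the primary acetate is also the thermodynamically favoured regioisomer, so 14 results with no stereocentre touched.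

**Compound list**
1 | (+)-sclareolide, (3aR,5aS,9aS,9bR)-3a,6,6,9a-tetramethyldecahydronaphtho[2,1-b]furan-2(1H)-one | C[C@@]1(OC(=O)C2)CC[C@H]3C(C)(C)CCC[C@]3(C)[C@H]12 | starting material
2 | 13,14,15,16-tetranorlabdane-8α,12-diol, (1R,2R,4aS,8aS)-1-(2-hydroxyethyl)-2,5,5,8a-tetramethyldecahydronaphthalen-2-ol | C[C@@]1(O)CC[C@H]2C(C)(C)CCC[C@]2(C)[C@H]1CCO | intermediate
3 | 8α-hydroxy-13,14,15,16-tetranorlabdan-12-yl acetate, 2-[(1R,2R,4aS,8aS)-2-hydroxy-2,5,5,8a-tetramethyldecahydronaphthalen-1-yl]ethyl acetate | C[C@@]1(O)CC[C@H]2C(C)(C)CCC[C@]2(C)[C@H]1CCOC(C)=O | intermediate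
4 | chlorosulfite ester of 3 at the tertiary 8α-oxygen (8α-O–S(=O)Cl) | C[C@@]1(OS(Cl)=O)CC[C@H]2C(C)(C)CCC[C@]2(C)[C@H]1CCOC(C)=O | intermediate
5 | 13,14,15,16-tetranorlabd-8(17)-en-12-yl acetate, 2-[(1S,4aS,8aS)-5,5,8a-trimethyl-2-methylidenedecahydronaphthalen-1-yl]ethyl acetate | C=C1CC[C@H]2C(C)(C)CCC[C@]2(C)[C@H]1CCOC(C)=O | intermediate
6 | 13,14,15,16-tetranorlabd-8(17)-en-12-ol, 2-[(1S,4aS,8aS)-5,5,8a-trimethyl-2-methylidenedecahydronaphthalen-1-yl]ethanol | C=C1CC[C@H]2C(C)(C)CCC[C@]2(C)[C@H]1CCO | intermediate
7 | alkoxytriphenylphosphonium bromide of 6 (12-O–PPh3 cation, bromide counter-ion) | C=C1CC[C@H]2C(C)(C)CCC[C@]2(C)[C@H]1CCO[P+](c1ccccc1)(c1ccccc1)c1ccccc1.[Br-] | intermediate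
8 | 12-bromo-13,14,15,16-tetranorlabd-8(17)-ene, (4aS,5S,8aS)-5-(2-bromoethyl)-1,1,4a-trimethyl-6-methylidenedecahydronaphthalene | C=C1CC[C@H]2C(C)(C)CCC[C@]2(C)[C@H]1CCBr | intermediate
9 | (E)-but-2-en-1-ol (trans-crotyl alcohol) | C/C=C/CO | starting material
10 | [(2R,3R)-3-methyloxiran-2-yl]methanol (trans-2,3-epoxybutan-1-ol) | C[C@H]1O[C@@H]1CO | intermediate
11 | {2-[(1S,4aS,8aS)-5,5,8a-trimethyl-2-methylidenedecahydronaphthalen-1-yl]ethyl}magnesium bromide | C=C1CC[C@H]2C(C)(C)CCC[C@]2(C)[C@H]1CC[Mg]Br | intermediate
12 | bis(2,6-di-tert-butyl-4-methylphenoxy){[(2R,3R)-3-methyloxiran-2-yl]methoxy}aluminium, oxirane oxygen chelated to aluminium | C[C@H]1O[C@@H]1CO[Al](Oc1c(cc(C)cc1C(C)(C)C)C(C)(C)C)Oc1c(cc(C)cc1C(C)(C)C)C(C)(C)C | intermediate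
13 | (13R,14S)-labd-8(17)-ene-14,15-diol, (2S,3R)-3-methyl-5-[(1S,4aS,8aS)-5,5,8a-trimethyl-2-methylidenedecahydronaphthalen-1-yl]pentane-1,2-diol | C=C1CC[C@H]2C(C)(C)CCC[C@]2(C)[C@H]1CC[C@@H](C)[C@H](O)CO | intermediate
14 | (13R,14S)-14-hydroxylabd-8(17)-en-15-yl acetate, (2S,3R)-2-hydroxy-3-methyl-5-[(1S,4aS,8aS)-5,5,8a-trimethyl-2-methylidenedecahydronaphthalen-1-yl]pentyl acetate | C=C1CC[C@H]2C(C)(C)CCC[C@]2(C)[C@H]1CC[C@@H](C)[C@H](O)COC(C)=O | target

**Step count and risks**
Total step count: 8. Longest linear sequence: 7 steps (steps 1–5, 7 and 8 from 1); step 6 is a one-step side branch from 9.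

The three steps most likely to fail:

Step 3, the regiochemistry of the dehydration: the 7-ene and 8(9)-ene isomers are hard to remove and would be carried along. The fallback sets out from 3 and comes back at 5. It replaces the base-driven anti elimination by an intramolecular syn elimination. The Burgess reagent (MeO2CN–SO2–NEt3 inner salt, benzene, 25 → 50 °C) converts the tertiary hydroxyl of 3 into 12-acetoxy-13,14,15,16-tetranorlabdan-8α-yl N-(methoxycarbonyl)sulfamate triethylammonium salt F1. This breaks down by an Ei pathway in which the sulfamate is its own base. On the rigid equatorial C8–O bond a C17 hydrogen reaches the syn-coplanar geometry most easily, so 5 is again the expected main product.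

Step 6, the epoxy alcohol: it is small, volatile and water-soluble, and the usual 90–94% ee would appear later as the (13S,14R) diastereomer of 13. The fallback sets out from 9 and comes back at 10. The epoxidation is run as before, but the alcohol is not isolated. It is esterified in the same pot (4-nitrobenzoyl chloride, Et3N, 0 °C) to the crystalline [(2R,3R)-3-methyloxiran-2-yl]methyl 4-nitrobenzoate F2. This is recrystallised to above 98% ee and 10 is released with K2CO3 in MeOH.

Step 7, the proposed new coupling: it can fail through attack at C2 (giving a 1,3-diol), through bromide opening the chelated oxirane (bromohydrin, then double inversion), or through the Grignard reagent adding to aluminium. The fallback uses known chemistry, sets out from 10 (with 11 made from 8 as in step 7) and comes back at 13. Epoxy alcohol 10 is protected (t-BuPh2SiCl, imidazole, CH2Cl2) as tert-butyl{[(2R,3R)-3-methyloxiran-2-yl]methoxy}diphenylsilane F3. This is opened with 11 and CuI (10 mol %) in THF at −30 °C; attack of the cuprate at C3 of O-protected trans-2,3-epoxybutanols, away from the inductively deactivated and shielded C2 and with inversion, is established. The product is the silyl ether 15-O-(tert-butyldiphenylsilyl)-(13R,14S)-labd-8(17)-ene-14,15-diol F4. Bu4NF in THF removes the silyl group and gives 13, at the price of two extra steps.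

**Further compounds**
F1 | step 3 | 12-acetoxy-13,14,15,16-tetranorlabdan-8α-yl N-(methoxycarbonyl)sulfamate triethylammonium salt | C[C@@]1(OS(=O)(=O)[N-]C(=O)OC)CC[C@H]2C(C)(C)CCC[C@]2(C)[C@H]1CCOC(C)=O.CC[NH+](CC)CC
F2 | step 6 | [(2R,3R)-3-methyloxiran-2-yl]methyl 4-nitrobenzoate | C[C@H]1O[C@@H]1COC(=O)c1ccc(cc1)[N+](=O)[O-]
F3 | step 7 | tert-butyl{[(2R,3R)-3-methyloxiran-2-yl]methoxy}diphenylsilane | C[C@H]1O[C@@H]1CO[Si](c1ccccc1)(c1ccccc1)C(C)(C)C
F4 | step 7 | 15-O-(tert-butyldiphenylsilyl)-(13R,14S)-labd-8(17)-ene-14,15-diol | C=C1CC[C@H]2C(C)(C)CCC[C@]2(C)[C@H]1CC[C@@H](C)[C@H](O)CO[Si](c1ccccc1)(c1ccccc1)C(C)(C)C
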